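A direct plan would take ring A from an arene: the Friedel–Crafts ketone 2-methoxy-1-(2,4,5-trimethoxyphenyl)ethan-1-one A1 would be joined by aldol addition and alcohol oxidation to 2,3-bis(benzyloxy)benzaldehyde A2 to give the 2-methoxy-1,3-diketone A3.
Ring A of A3 would be oxidised with (NH4)2Ce(NO3)6 to the acylquinone A4, ring C would be closed by adding the diketone enolate oxygen to the quinone to give the 5,8-dihydroxyflavone A5, and 8-O-methylation and debenzylation would finish.
Weak point 1, the oxidative demethylation with tetravalent cerium: it would have to pick the trimethoxyarene in the presence of an oxidisable 2-alkoxy-1,3-dicarbonyl and two benzyl ethers, and it would deliver an acylquinone too labile to purify.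
Weak point 2, the closure of ring C onto the quinone: an O–C bond formation with internal redox that has no close precedent; C-attack, hemiketal formation and intermolecular electron exchange would compete, and a failure would strand the longest linear stretch.
Weak point 3, the oxidation-state detour: ring A would be bought with the wrong pattern, so alcohol oxidation, quinone formation, internal reduction and remethylation of one of two para hydroxyls would be spent without building skeleton.

**Retrosynthetic overview**
Ring A carries 5-OH para to 8-OMe with C6–H and 7-OMe in between, which is the pattern a 3,4-dimethoxy-4-alkenylcyclobut-2-enone delivers on ring expansion; ring A would therefore be made last, on the C5=C6 bond of a preformed 4-pyranone (ring C), which becomes C4a–C8a.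
Key disconnections: C5–C4a (step 7: thermal 4π opening of cyclobutenone 13, 6π electrocyclisation of the dienylketene, tautomerisation), C8–C8a (step 6: C6-lithiated pyranone 7 plus methyl semisquarate 10, alkoxide methylated in the same flask) and C2–C1' (step 4: Suzuki coupling).
Ring order: ring B (bought, catechol as acetonide) is attached to ring C (bought as 3-hydroxy-4H-pyran-4-one) and ring A is closed last, whereas the direct plan closes ring C last between two finished arenes.
No quinone, cerium oxidation or redox detour is needed: 5-OH comes from the ketene carbon, 8-OMe from the methylated carbinol, 7-OMe and C6–H from the semisquarate, so the two para oxygens are told apart before ring A exists.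
Key step: step 7

Assumption: dimethyl squarate is taken to follow the hydride reduction and acid-induced loss of alcohol by which dialkyl squarates give 3-alkoxycyclobut-3-ene-1,2-diones; flavone numbering is used for ring positions of 13 to 17.

Step 1
Reactants: 1 2,2-dimethyl-1,3-benzodioxole
Product: 3 2-(2,2-dimethyl-1,3-benzodioxol-4-yl)-4,4,5,5-tetramethyl-1,3,2-dioxaborolane, via aryllithium 2 (not isolated)
Conditions: n-BuLi (1.1 equiv), THF, 0 °C → rt; 2-isopropoxy-4,4,5,5-tetramethyl-1,3,2-dioxaborolane (1.2 equiv), −78 °C → rt; H2O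
Reagents that add atoms: 2-isopropoxy-4,4,5,5-tetramethyl-1,3,2-dioxaborolane, CC(C)OB1OC(C)(C)C(C)(C)O1
Why: Directed ortho-lithiation should occur at C4, which is acidified by the ring oxygen (the quaternary C2 offers no acetal proton), and the aryllithium is trapped by the isopropoxy pinacol borate.

Step 2
Reactants: 4 3-hydroxy-4H-pyran-4-one (pyromeconic acid)
Product: 5 2-bromo-3-hydroxy-4H-pyran-4-one
Conditions: N-bromosuccinimide (1.0 equiv), MeCN, 0 °C → rt, dark
Reagents that add atoms: N-bromosuccinimide, O=C1CCC(=O)N1Br
Why: Electrophilic bromination of the enolic 3-hydroxy-4-pyranone should take place at C2, the enol β-carbon next to the hydroxyl, where this ring class undergoes halogenation, Mannich and aldol reactions.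

Step 3
Reactants: 5 2-bromo-3-hydroxy-4H-pyran-4-one
Product: 6 2-bromo-3-methoxy-4H-pyran-4-one
Conditions: MeI (1.5 equiv), K2CO3 (1.5 equiv), acetone, rt → 40 °C
Reagents that add atoms: iodomethane, CI
Why: Williamson O-methylation of the acidic enolic hydroxyl needs only carbonate, and the weakly nucleophilic pyranone oxide should not displace the 2-bromide at this temperature.

Step 4
Reactants: 6 2-bromo-3-methoxy-4H-pyran-4-one; 3 2-(2,2-dimethyl-1,3-benzodioxol-4-yl)-4,4,5,5-tetramethyl-1,3,2-dioxaborolane
Product: 7 2-(2,2-dimethyl-1,3-benzodioxol-4-yl)-3-methoxy-4H-pyran-4-one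
Conditions: Pd(PPh3)4 (5 mol%), K3PO4 (3 equiv), 1,4-dioxane–H2O (10:1), 85 °C, Ar
Reagents that add atoms: none
Why: Suzuki–Miyaura coupling should be easy because the C2–Br bond is a vinylogous acyl bromide that adds readily to zerovalent palladium, and the pinacol boronate transmetalates under phosphate activation.

Step 5
Reactants: 8 3,4-dimethoxycyclobut-3-ene-1,2-dione (dimethyl squarate)
Product: 10 3-methoxycyclobut-3-ene-1,2-dione (methyl semisquarate), via carbinol 9 (not isolated)
Conditions: LiAlH(OtBu)3 (1.1 equiv), THF, −78 → −20 °C; 1 M HCl quench; crude 9, conc. HCl (cat.), CH2Cl2, rt; used at once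
Reagents that add atoms: water, O
Why: The hindered hydride reduces one squarate carbonyl to carbinol 9, and acid ionises the allylic hydroxyl to an oxocarbenium ion at the neighbouring C–OMe carbon, which water converts into the new carbonyl with loss of methanol.

Step 6
Reactants: 7 2-(2,2-dimethyl-1,3-benzodioxol-4-yl)-3-methoxy-4H-pyran-4-one; 10 3-methoxycyclobut-3-ene-1,2-dione
Product: 13 4-[6-(2,2-dimethyl-1,3-benzodioxol-4-yl)-5-methoxy-4-oxo-4H-pyran-2-yl]-3,4-dimethoxycyclobut-2-en-1-one (racemic), via lithiopyranone 11 (not isolated), via lithium alkoxide 12 (not isolated)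
Conditions: lithium 2,2,6,6-tetramethylpiperidide (LiTMP, 1.1 equiv), THF, −78 °C, 20 min; 10 (1.2 equiv), −78 °C, 30 min; MeOTf (1.5 equiv), −78 → −20 °C; aq. NaHCO3
Reagents that add atoms: methyl trifluoromethanesulfonate, COS(=O)(=O)C(F)(F)F
Why: The hindered lithium amide should remove C6–H next to the ring oxygen of 7 as it removes C2–H of chromones, the vinyllithium adds 1,2 to the ketone-like carbonyl of 10 (the one flanked by C–OMe, not the vinylogous ester carbonyl), and the tertiary lithium alkoxide is O-methylated in the flask; the new quaternary stereocentre is racemic and disappears in step 7.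

Step 7
Reactants: 13 4-[6-(2,2-dimethyl-1,3-benzodioxol-4-yl)-5-methoxy-4-oxo-4H-pyran-2-yl]-3,4-dimethoxycyclobut-2-en-1-one
Product: 16 2-(2,2-dimethyl-1,3-benzodioxol-4-yl)-5-hydroxy-3,7,8-trimethoxy-4H-chromen-4-one, via dienylketene 14 (not isolated), via cyclohexadienone 15 (not isolated)
Conditions: toluene (0.02 M, degassed, dry), 110 °C, Ar, 2 h
Reagents that add atoms: none
Why: Heating should open the cyclobutenone by conrotatory 4π-electrocyclic cleavage of the C1–C4 bond, and because the donor 4-methoxy group rotates outward, the pyranyl group turns inward and the (Z)-dienylketene 14 has the pyranone C5=C6 bond next to the ketene. 14 then undergoes 6π-electrocyclisation between the electrophilic ketene carbon and pyranone C5 (the α-carbon of the vinylogous ester), which forms the C5–C4a bond and closes ring A as a six-membered ring in the only mode the triene allows; the C4a–H of cyclohexadienone 15, flanked by two carbonyls, then shifts to oxygen to give the phenol. The closest known reaction is the Moore rearrangement of squarate-derived 4-aryl-, 4-heteroaryl- and 4-alkenyl-4-alkoxy (or 4-hydroxy) cyclobutenones to 4-alkoxyphenols and annulated hydroquinones. No stereocentre survives: C4 of 13 becomes the aromatic C8, and C4a of 15 is planarised on tautomerisation. The step needs inward rotation of the pyranyl group, secured by the outward preference of the methoxy donor, and ring closure before the ketene is intercepted, secured by high dilution, exclusion of protic nucleophiles and the absence of a free hydroxyl that could divert the ketene to a furanone. The substitution pattern is fixed by the connectivity of 13: ketene carbonyl to 5-OH (hydrogen-bonded to C4=O), ring CH to C6–H, C–OMe to 7-OMe and the methylated carbinol carbon to 8-OMe.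

Step 8
Reactants: 16 2-(2,2-dimethyl-1,3-benzodioxol-4-yl)-5-hydroxy-3,7,8-trimethoxy-4H-chromen-4-one
Product: 17 2-(2,3-dihydroxyphenyl)-5-hydroxy-3,7,8-trimethoxy-4H-chromen-4-one (5,2',3'-trihydroxy-3,7,8-trimethoxyflavone)
Conditions: CF3CO2H–H2O (9:1), rt
Reagents that add atoms: none
Why: Acid hydrolysis of the catechol isopropylidene ketal releases acetone, while the three methyl ethers and the chelated 5-hydroxychromone should be stable to aqueous trifluoroacetic acid.

**Compound list**
1 | 2,2-dimethyl-1,3-benzodioxole | CC1(C)Oc2ccccc2O1 | starting material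
2 | (2,2-dimethyl-1,3-benzodioxol-4-yl)lithium | [Li]c1cccc2OC(C)(C)Oc12 | intermediate (not isolated)
3 | 2-(2,2-dimethyl-1,3-benzodioxol-4-yl)-4,4,5,5-tetramethyl-1,3,2-dioxaborolane | CC1(C)OB(OC1(C)C)c1cccc2OC(C)(C)Oc12 | intermediate
4 | 3-hydroxy-4H-pyran-4-one (pyromeconic acid) | O=c1ccocc1O | starting material
5 | 2-bromo-3-hydroxy-4H-pyran-4-one | O=c1ccoc(Br)c1O | intermediate
6 | 2-bromo-3-methoxy-4H-pyran-4-one | COc1c(Br)occc1=O | intermediate
7 | 2-(2,2-dimethyl-1,3-benzodioxol-4-yl)-3-methoxy-4H-pyran-4-one | COc1c(-c2cccc3OC(C)(C)Oc23)occc1=O | intermediate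
8 | 3,4-dimethoxycyclobut-3-ene-1,2-dione (dimethyl squarate) | COC1=C(OC)C(=O)C1=O | starting material
9 | 4-hydroxy-2,3-dimethoxycyclobut-2-en-1-one (racemic) | COC1=C(OC)C(O)C1=O | intermediate (not isolated)
10 | 3-methoxycyclobut-3-ene-1,2-dione (methyl semisquarate) | COC1=CC(=O)C1=O | intermediate
11 | [6-(2,2-dimethyl-1,3-benzodioxol-4-yl)-5-methoxy-4-oxo-4H-pyran-2-yl]lithium | [Li]c1cc(=O)c(OC)c(-c2cccc3OC(C)(C)Oc23)o1 | intermediate (not isolated)
12 | lithium 1-[6-(2,2-dimethyl-1,3-benzodioxol-4-yl)-5-methoxy-4-oxo-4H-pyran-2-yl]-2-methoxy-4-oxocyclobut-2-en-1-olate (racemic) | [Li]OC1(c2cc(=O)c(OC)c(-c3cccc4OC(C)(C)Oc34)o2)C(OC)=CC1=O | intermediate (not isolated)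
13 | 4-[6-(2,2-dimethyl-1,3-benzodioxol-4-yl)-5-methoxy-4-oxo-4H-pyran-2-yl]-3,4-dimethoxycyclobut-2-en-1-one (racemic) | COC1=CC(=O)C1(OC)c1cc(=O)c(OC)c(-c2cccc3OC(C)(C)Oc23)o1 | intermediate
14 | (3Z)-4-[6-(2,2-dimethyl-1,3-benzodioxol-4-yl)-5-methoxy-4-oxo-4H-pyran-2-yl]-3,4-dimethoxybuta-1,3-dien-1-one (dienylketene) | O=C=C/C(OC)=C(/OC)c1cc(=O)c(OC)c(-c2cccc3OC(C)(C)Oc23)o1 | intermediate (not isolated)
15 | 2-(2,2-dimethyl-1,3-benzodioxol-4-yl)-3,7,8-trimethoxy-4H-chromene-4,5(4aH)-dione (racemic at C4a) | COC1=CC(=O)C2C(=O)C(OC)=C(c3cccc4OC(C)(C)Oc34)OC2=C1OC | intermediate (not isolated)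
16 | 2-(2,2-dimethyl-1,3-benzodioxol-4-yl)-5-hydroxy-3,7,8-trimethoxy-4H-chromen-4-one | COc1cc(O)c2c(=O)c(OC)c(-c3cccc4OC(C)(C)Oc34)oc2c1OC | intermediate
17 | 2-(2,3-dihydroxyphenyl)-5-hydroxy-3,7,8-trimethoxy-4H-chromen-4-one | COc1cc(O)c2c(=O)c(OC)c(-c3cccc(O)c3O)oc2c1OC | target

**Step count and risks**
Total steps: 8. Longest linear sequence: 6 (steps 2, 3, 4, 6, 7, 8).

Steps most likely to fail:

1. Step 6. The hindered tertiary alkoxide may be captured slowly while methyl triflate alkylates the pyranone carbonyl oxygen, or the lithiated pyranone may add to unmetalated 7 before it meets 10. Fallback, setting out from 7 and 10 and coming back at 16: the alkoxide 12 would be quenched with aqueous NH4Cl to give the free carbinol 4-[6-(2,2-dimethyl-1,3-benzodioxol-4-yl)-5-methoxy-4-oxo-4H-pyran-2-yl]-4-hydroxy-3-methoxycyclobut-2-en-1-one F1. Thermolysis of F1 (toluene, 110 °C, Ar) by the same ring opening and 6π closure should give the hydroquinone 2-(2,2-dimethyl-1,3-benzodioxol-4-yl)-5,8-dihydroxy-3,7-dimethoxy-4H-chromen-4-one F2. The two para hydroxyls would then be told apart after the annulation: MeI (1.05 equiv), K2CO3, acetone under argon should methylate only 8-OH, since 5-OH is held in the hydrogen bond to C4=O, which gives 16. Should the metalation itself be the obstacle, the annulation under point 2 needs no lithiated pyranone.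

2. Step 7. The dienylketene may be consumed by dimerisation or by adventitious nucleophiles faster than it closes onto the enone carbon of the pyranone. Fallback, setting out from 7 and coming back at 16: ring A would be built by a polar Hauser–Kraus-type annulation in which the pyranone is the Michael acceptor. Commercial 4-methoxyfuran-2(5H)-one would be brominated at C5 (N-bromosuccinimide, radical initiator) to 5-bromo-4-methoxyfuran-2(5H)-one F3, and sodium benzenesulfinate would convert this into 4-methoxy-5-(phenylsulfonyl)furan-2(5H)-one F4. The anion of F4 (LiOtBu, THF, −78 → 0 °C) should add through C5 to C6 of 7; the resulting pyranone enolate closes onto the lactone carbonyl, benzenesulfinate is lost and enolisation gives the hydroquinone F2 named above. 8-O-Methylation as under point 1 then gives 16.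

3. Step 4. Aqueous base may hydrolyse the vinylogous acyl bromide, and the ortho-oxygenated boronate may lose boron by protonolysis before transmetalation. Fallback, setting out from 1 and 6 and coming back at 7: the aryllithium 2 would be transmetalated with ZnCl2 to (2,2-dimethyl-1,3-benzodioxol-4-yl)zinc chloride F5 and coupled with 6 in a base-free, anhydrous Negishi reaction (Pd(PPh3)4, THF, 55 °C), which also makes step 1 unnecessary.

**Further compounds**
F1 | step 6 | 4-[6-(2,2-dimethyl-1,3-benzodioxol-4-yl)-5-methoxy-4-oxo-4H-pyran-2-yl]-4-hydroxy-3-methoxycyclobut-2-en-1-one (racemic) | COC1=CC(=O)C1(O)c1cc(=O)c(OC)c(-c2cccc3OC(C)(C)Oc23)o1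
F2 | step 6 | 2-(2,2-dimethyl-1,3-benzodioxol-4-yl)-5,8-dihydroxy-3,7-dimethoxy-4H-chromen-4-one | COc1cc(O)c2c(=O)c(OC)c(-c3cccc4OC(C)(C)Oc34)oc2c1O
F3 | step 7 | 5-bromo-4-methoxyfuran-2(5H)-one (racemic) | COC1=CC(=O)OC1Br
F4 | step 7 | 4-methoxy-5-(phenylsulfonyl)furan-2(5H)-one (racemic) | COC1=CC(=O)OC1S(=O)(=O)c1ccccc1
F5 | step 4 | (2,2-dimethyl-1,3-benzodioxol-4-yl)zinc chloride | Cl[Zn]c1cccc2OC(C)(C)Oc12
A1 | direct plan | 2-methoxy-1-(2,4,5-trimethoxyphenyl)ethan-1-one | COCC(=O)c1cc(OC)c(OC)cc1OC
A2 | direct plan | 2,3-bis(benzyloxy)benzaldehyde | O=Cc1cccc(OCc2ccccc2)c1OCc1ccccc1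
A3 | direct plan | 1-[2,3-bis(benzyloxy)phenyl]-2-methoxy-3-(2,4,5-trimethoxyphenyl)propane-1,3-dione | COc1cc(OC)c(OC)cc1C(=O)C(OC)C(=O)c1cccc(OCc2ccccc2)c1OCc1ccccc1
A4 | direct plan | 1-[2,3-bis(benzyloxy)phenyl]-2-methoxy-3-(4-methoxy-3,6-dioxocyclohexa-1,4-dien-1-yl)propane-1,3-dione | COC1=CC(=O)C(C(=O)C(OC)C(=O)c2cccc(OCc3ccccc3)c2OCc2ccccc2)=CC1=O
A5 | direct plan | 2-[2,3-bis(benzyloxy)phenyl]-5,8-dihydroxy-3,7-dimethoxy-4H-chromen-4-one | COc1cc(O)c2c(=O)c(OC)c(-c3cccc(OCc4ccccc4)c3OCc3ccccc3)oc2c1O
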